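Germacrane numbering is used throughout (ring C1–C10, C14 on C10, C15 on C4, C11–C13 on C7). "Ring-trans" for C1=C10 refers to the ring bonds C9 and C2; its CIP descriptor is Z once C14 carries oxygen.

## The problem

The target is a heliangolide-type germacranolide: a ten-membered carbocycle carrying a trans 1,10-epoxide, a Z-trisubstituted C4=C5 alkene, a γ-lactone trans-fused at C6/C7 with an exocyclic C11=C13 methylene, a methacrylate on O8 and an acetate on O14. Five stereocentres must be set (1R, 6R, 7R, 8R, 10S). C8 is the only one that can sensibly be bought; it then has to steer C7 (C11 cis to O8) and C6 (O6 trans to both C11 and O8) across a flexible ring. The epoxide (1β,10α) has no neighbouring centre and depends on ring conformation and on delivery from the C14 hydroxyl. The α-methylene lactone and the methacrylate are Michael acceptors, the epoxide and the 1,5-diene cyclise transannularly under acid, the lactone oxygen is allylic, and the diene can undergo Cope rearrangement on heating; these groups therefore arrive late, in the order methylene lactone, methacrylate, epoxide, acetate. The enabling feature is the unit C10=C1–C2–C3–C4=C5: a cyclodeca-1,5-diene is the formal cycloreversion product of a bicyclo[2.2.0]hexane, so C1–C4 can come from a cyclobutene and C5/C10 from the alkene of a six-membered ring C5–C6–C7–C8–C9–C10. Because O6 sits next to C5, that ring can be a cyclohexenone (C6=O, C5=C10), which serves as the chromophore for a [2+2] photocycloaddition, later as the handle for C7 and C6, and as the reason the C4=C5 bond settles as the ring-cis enone.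

## Retrosynthesis

**25 ⇒ 23.** The acetate C–O bond and the two epoxide C–O bonds (C1–O, C10–O) are cut last. The free C14 hydroxyl of triene 23 is what makes C1=C10 the only alkene a vanadium peroxide will touch; a peracid on the acetate would prefer the more electron-rich C4=C5 bond. The forward steps (24, then 25) must be neutral or mildly basic, because a 1,10-epoxygermacrene does not survive acid.

**23 ⇒ 20.** The methacrylate acyl–O8 bond is cut and both oxygens are masked: O8 as a p-methoxybenzyl ether, O14 as a tert-butyldiphenylsilyl ether (20, via 22 and 21). The pair is orthogonal (DDQ, then buffered fluoride), neither needs strong acid or base next to the methylene lactone, and neither absorbs where the enone will be irradiated. A MOM ether at O8 was rejected because removing it late needs acid.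

**20 ⇒ 14.** The lactone is taken apart in the classical order: the C11=C13 methylene (Mannich/elimination on lactone 17), the O6–C12 lactone bond together with the C6–H bond (reduction of keto ester 15), and the C7–C11 bond (enolate alkylation of dienone 14). This sequence is chosen over a one-step radical annulation because the C6 ketone singles out C7 and C6 among three ring alkenes. The forward steps must place C11 cis to O8 and O6 trans to C11; these are the two centres the ten-membered ring has to control.

**14 ⇒ 13.** The bonds C5–C10 and C1–C4 are formed in the retrosynthetic sense, folding the ten-membered E,Z-dienone into the tricyclo[4.4.0.0^2,5]decanone 13. Ring expansion by fragmentation avoids any macrocyclisation at high dilution. It must be run with the C6 ketone in place, since the carbonyl both eases the cleavage and makes the conjugated C4=C5 bond ring-cis. The forward reaction must open the bicyclohexane without Cope rearrangement of the product.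

**13 ⇒ 10 + 12.** The bonds C4–C5 and C1–C10 are cut, giving enone 10 and 1-methylcyclobutene 12. Compared with any cut of the ten-membered ring itself this reduces the problem to a monocyclic enone with one stereocentre and a C5 hydrocarbon. The forward photocycloaddition must be head-to-head (methyl-bearing C4 to the enone α-carbon C5); its four new centres need no control because the next step removes them.

**10 ⇒ 1; 12 ⇒ 11.** Enone 10 maps onto (−)-shikimic acid 1: the carboxyl carbon becomes C14, C5 of the acid becomes C8 with the correct configuration, C3 becomes the C6 carbonyl and the C4 oxygen is removed (via 3–9). C3 of the acid in fact also has the configuration of C6, but it has to be spent on the chromophore. The alkene 12 comes from commercial methylenecyclobutane 11 by isomerisation.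

## Roads not taken

**Alternative 1:** electroreductive decarboxylative radical macrocyclisation. The cut is C7–C8. Cathodic reduction of a C8 N-acyloxyphthalimide releases CO2 and an α-silyloxy radical that adds to C7 of a sulfonylmethyl butenolide; loss of sulfinate forms the ring, the C7–C8 bond and the C11=C13 methylene at once, giving the 8-O-silyl ether A1 with epoxide and acetate already in place.
- Merits: A1 is two steps from the target, there is no thermal stage and no strong base near the lactone, and the epoxide can be set on an open chain by reagent control. In both respects this road is better than the chosen one, which needs nine steps after its key step and relies on ring conformation for the epoxide.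
- Weak points: a ten-membered ring is closed by an open-chain radical at high dilution with premature reduction as a competitor. C7 and C8 are both created in that step from a planar radical and a planar acceptor, with only C6 and the remote epoxide to bias them. The open-chain precursor needs the Z-alkene, the epoxide and the butenolide centre made separately.
- Against it the chosen plan sets: ring formation by fragmentation with no entropic penalty, and C8 taken from the chiral pool, not from a radical step.

**Alternative 2:** carbocycle first, Mn(OAc)3 lactone annulation. The cuts are C7–C11 and O–C6. Mn(OAc)3 (trivalent manganese) oxidises tert-butyl hydrogen malonate to a radical that adds to C7 of a ring C6=C7 alkene; oxidation and capture by the carboxylate at C6 give lactone A2 with a C11 ester.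
- Merits: the lactone ring arrives in one step with an activating group that allows a one-step decarboxylative methylenation, against four operations in the chosen plan.
- Weak points: it leaves the ten-membered ring unsolved. The electrophilic radical must choose the disubstituted C6=C7 bond over two more nucleophilic trisubstituted alkenes and a methacrylate. The C6 radical or cation is allylic and can be captured at C4 or cyclise across the ring. Hot acetic acid is a poor medium for a germacratriene. C6 and C7 still depend on ring conformation.
- Against it the chosen plan sets: the C6 ketone makes C7 and C6 the only reactive sites.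

**Alternative 3:** transannular [2,3]-Wittig contraction. The cut is C6–C7. n-BuLi deprotonates C6 of a thirteen-membered diallylic ether and the carbanion shifts onto C7 as O–C13 breaks, giving the ten-membered C6 alcohol A3 with the C11=C13 methylene built in.
- Merits: C6 and C7 are set together through an ordered five-membered transition state, a better stereochemical argument than the stepwise enolate and hydride steps of the chosen plan; nothing is heated to 180 °C; the large ether ring is easier to close than a ten-membered carbocycle.
- Weak points: lithiation must be regioselective between two allylic ether positions and the [1,2]-shift competes. The thirteen-membered ether with three defined alkenes is long to make. A3 still needs C12 oxidised from a protected alcohol to the acid level and a MOM ether removed with acid beside the methylene lactone.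
- Against it the chosen plan sets: the carbocycle appears two steps after a monocyclic enone, and the end game is free of acid.

Key step: step 10

## Route

Remark: 13 is written as the facial isomer from addition anti to the C8 ether; the syn-facial isomer, if it forms, differs only at the four centres that step 11 destroys and is carried forward with it.

Step 1
Reactants: 1 (−)-shikimic acid
Product: 3 methyl 3,4-O-isopropylideneshikimate (5-OH free), via methyl shikimate 2 (not isolated)
Conditions: MeOH, CSA (cat.), reflux; evaporate; then 2,2-dimethoxypropane, acetone, CSA (cat.), 23 °C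
Reagents that add atoms: methanol, CO; 2,2-dimethoxypropane, COC(C)(C)OC
Why: Fischer esterification followed by acid-catalysed transketalisation; only the cis-3,4-diol can form the five-membered acetonide, so the 5-hydroxyl stays free and no stereocentre is touched.

Step 2
Reactants: 3 methyl 3,4-O-isopropylideneshikimate
Product: 4 3,4-O-isopropylideneshikimyl alcohol (C7 primary allylic alcohol; 5-OH free)
Conditions: i-Bu2AlH (4 equiv), CH2Cl2, −78 → 0 °C
Reagents that add atoms: none
Why: i-Bu2AlH reduces the conjugated ester 1,2 to the allylic alcohol; the acetonide and the aluminium alkoxide of the 5-hydroxyl are inert.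

Step 3
Reactants: 4 3,4-O-isopropylideneshikimyl alcohol
Product: 5 7-O-TBDPS ether of 4 (5-OH free)
Conditions: t-BuPh2SiCl (1.05 equiv), imidazole, CH2Cl2, 0 °C
Reagents that add atoms: tert-butyldiphenylsilyl chloride, CC(C)(C)[Si](Cl)(c1ccccc1)c1ccccc1
Why: Silylation with the bulky chlorosilane is selective for the primary allylic hydroxyl over the secondary one beside the acetonide.

Step 4
Reactants: 5 7-O-TBDPS ether of 4
Product: 6 5-O-PMB-7-O-TBDPS-3,4-O-isopropylideneshikimyl alcohol
Conditions: NaH, 4-MeOC6H4CH2Cl, Bu4NI (cat.), THF/DMF, 0 → 23 °C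
Reagents that add atoms: 4-methoxybenzyl chloride, COc1ccc(CCl)cc1
Why: Williamson etherification of the secondary alkoxide; no ester remains that could undergo base-induced elimination, and the primary silyl ether tolerates NaH at this temperature.

Step 5
Reactants: 6 5-O-PMB-7-O-TBDPS-3,4-O-isopropylideneshikimyl alcohol
Product: 7 5-O-PMB-7-O-TBDPS-shikimyl alcohol (3,4-diol; ring centres as in 1)
Conditions: AcOH/H2O (4:1), 40 °C
Reagents that add atoms: none
Why: Mild aqueous acid hydrolyses the cis-fused acetonide while the PMB and TBDPS ethers survive.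

Step 6
Reactants: 7 5-O-PMB-7-O-TBDPS-shikimyl alcohol
Product: 8 (5R,6S)-6-hydroxy-5-[(4-methoxybenzyl)oxy]-3-{[(tert-butyldiphenylsilyl)oxy]methyl}cyclohex-2-en-1-one
Conditions: MnO2 (activated, excess), CH2Cl2, 23 °C
Reagents that add atoms: none
Why: MnO2 oxidises only the allylic hydroxyl of the diol, giving the α′-hydroxy enone; the two remaining centres are untouched under these neutral conditions.

Step 7
Reactants: 8 α′-hydroxy enone
Product: 9 (1S,6R)-6-[(4-methoxybenzyl)oxy]-2-oxo-4-{[(tert-butyldiphenylsilyl)oxy]methyl}cyclohex-3-en-1-yl acetate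
Conditions: Ac2O, pyridine, DMAP (cat.), CH2Cl2, 0 °C
Reagents that add atoms: acetic anhydride, CC(=O)OC(C)=O
Why: Acylation of the α-ketol turns the hydroxyl into a leaving group for reductive cleavage; the weak base and low temperature avoid elimination of the β-ether.

Step 8
Reactants: 9 α′-acetoxy enone
Product: 10 (5R)-5-[(4-methoxybenzyl)oxy]-3-{[(tert-butyldiphenylsilyl)oxy]methyl}cyclohex-2-en-1-one
Conditions: SmI2 (2.2 equiv), THF/MeOH, −78 °C
Reagents that add atoms: none
Why: Electron transfer from divalent samarium to the ketone expels the α-acetate (reductive cleavage of an α-acyloxy ketone); methanol protonates the trivalent samarium enolate at −78 °C before the β-ether can eliminate, leaving the future C8 as the only stereocentre.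

Step 9
Reactants: 11 methylenecyclobutane
Product: 12 1-methylcyclobutene
Conditions: Na/Al2O3 (cat.), neat, 23 °C; spinning-band distillation (bp 37 °C)
Reagents that add atoms: none
Why: Base-catalysed allylic isomerisation toward the more stable endocyclic trisubstituted alkene; residual 11 is removed by fractional distillation.

Step 10
Reactants: 10 (5R)-enone; 12 1-methylcyclobutene
Product: 13 cis,anti,cis-tricyclo[4.4.0.0^2,5]decan-7-one (germacrane C6 ketone; C8 OPMB; C10 CH2OTBDPS; C4 methyl; bonds C4–C5 and C1–C10 new)
Conditions: hν (350 nm, Pyrex), 12 (15 equiv), CH2Cl2, degassed, −30 °C; then brief filtration through basic Al2O3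
Reagents that add atoms: none
Why: Light of 350 nm excites only the enone, which crosses to its triplet and adds stepwise to the strained alkene of 12 through triplet 1,4-diradicals; after spin inversion, radical–radical coupling closes the central cyclobutane, so the one new ring arises by diradical collapse and completes a bicyclo[2.2.0]hexane (the known enone–cyclobutene [2+2] photocycloaddition). The selectivity needed is head-to-head regiochemistry, C4 to C5 and C1 to C10: every path to the head-to-tail isomer would have to join the two fully substituted carbons C10 and C4, whereas the productive diradical formed by C1–C10 bonding is an α-keto radical at C5 and a tertiary radical at C4. C5/C10 end cis because a trans-fused six–four ring is strained and epimerises at C5 on basic alumina; C1/C4 are cis by the cyclobutene ring; the outer rings are anti because 12 approaches with its CH2CH2 bridge turned away from the six-membered ring; the enone face anti to the C8 ether is preferred. None of these four centres has to be controlled, because step 11 destroys them all and both facial isomers converge. The PMB and TBDPS arenes do not absorb at 350 nm, and electron transfer from the anisyl ring to the enone triplet is endergonic. The excess of volatile 12 is recovered by distillation.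

Step 11
Reactants: 13 tricyclic photoadduct
Product: 14 (2Z,6Z,9R)-9-[(4-methoxybenzyl)oxy]-3-methyl-7-{[(tert-butyldiphenylsilyl)oxy]methyl}cyclodeca-2,6-dien-1-one (germacra-1(10),4-dien-6-one: C4=C5 Z and C1=C10 ring-trans)
Conditions: o-C6H4Cl2 (0.01 M, degassed), BHT (cat.), base-washed sealed tube, 180 °C, short heating
Reagents that add atoms: none
Why: Thermal cycloreversion of the bicyclo[2.2.0]hexane cleaves C5–C10 and C1–C4, turning the two bonds made in step 10 into the C4=C5 and C1=C10 π bonds and releasing the ten-membered ring. The C6 carbonyl stabilises the C5 radical of the diradical pathway and lets the conjugated alkene settle as the ring-cis enone, while the cis,anti,cis geometry delivers the ring-trans C1=C10 bond. The E,Z-1,5-diene needs a boat-like transition state for Cope rearrangement and should survive short heating.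

Step 12
Reactants: 14 dienone
Product: 15 methyl 2-[(1R,3Z,7Z,10R)-10-[(4-methoxybenzyl)oxy]-4-methyl-2-oxo-8-{[(tert-butyldiphenylsilyl)oxy]methyl}cyclodeca-3,7-dien-1-yl]acetate (germacrane 7R,8R)
Conditions: LiN(i-Pr)2, THF, −78 °C; BrCH2CO2Me, DMPU, −78 → −45 °C
Reagents that add atoms: methyl bromoacetate, COC(=O)CBr
Why: Kinetic deprotonation of the enone at its only α′-CH2 gives the cross-conjugated C6–C7 lithium enolate, which is C-alkylated by the reactive bromoacetate. The C8–C9 bond stands roughly perpendicular to the enolate plane and blocks the transannular face; attack on the outer face with the C8–O bond lying in the enolate plane, where it cannot overlap with the π system and so cannot eliminate, puts C11 cis to O8 (7R). The centre stays epimerisable and its configuration is checked before step 13.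

Step 13
Reactants: 15 keto ester
Product: 17 (3aR,4R,6Z,10Z,11aR)-4-[(4-methoxybenzyl)oxy]-10-methyl-6-{[(tert-butyldiphenylsilyl)oxy]methyl}-3a,4,5,8,9,11a-hexahydrocyclodeca[b]furan-2(3H)-one (trans-fused 12,6α-olide), via hydroxy ester 16 (not isolated)
Conditions: NaBH4, CeCl3·7H2O, MeOH/THF, −40 °C; then PPTS (cat.), toluene, 50 °C
Reagents that add atoms: none
Why: Luche reduction is 1,2-selective for the enone. With the C7–C8 bond eclipsing the carbonyl, the arrangement found in heliangolides, the C7 side chain shields one face and hydride enters anti to it, giving the 6α-alcohol (trans to C11, anti to O8). Mild acid then closes the trans-fused γ-lactone with loss of methanol.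

Step 14
Reactants: 17 lactone
Product: 20 8β-(4-methoxybenzyloxy)-14-(tert-butyldiphenylsilyloxy)germacra-1(10),4Z,11(13)-trien-12,6α-olide, via Mannich base 18 (not isolated), via methiodide 19 (not isolated)
Conditions: LiN(i-Pr)2, THF, −78 °C; CH2=NMe2+ I−, −78 → 0 °C; then MeI, MeOH, 23 °C; then aq. NaHCO3/CH2Cl2
Reagents that add atoms: Eschenmoser's salt, C=[N+](C)C.[I-]
Why: Mannich reaction of the lactone enolate, exhaustive N-methylation and base-induced elimination of trimethylamine, the standard α-methylenation of γ-lactones; C6 and C7 are not enolisable and both ethers tolerate the sequence.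

Step 15
Reactants: 20 PMB ether
Product: 21 8β-hydroxy-14-(tert-butyldiphenylsilyloxy)germacra-1(10),4Z,11(13)-trien-12,6α-olide
Conditions: DDQ, CH2Cl2/pH 7 buffer (10:1), 0 °C
Reagents that add atoms: none
Why: Oxidative cleavage of the p-methoxybenzyl ether under buffered, neutral conditions; the silyl ether, the diene and the methylene lactone are not oxidised.

Step 16
Reactants: 21 C8 alcohol
Product: 22 8β-methacryloyloxy-14-(tert-butyldiphenylsilyloxy)germacra-1(10),4Z,11(13)-trien-12,6α-olide
Conditions: methacrylic anhydride, Et3N, DMAP (cat.), CH2Cl2, 0 → 23 °C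
Reagents that add atoms: methacrylic anhydride, C=C(C)C(=O)OC(=O)C(C)=C
Why: DMAP-catalysed acylation at the acyl carbon, so C8 keeps its configuration; tertiary amines do not add irreversibly to the methylene lactone.

Step 17
Reactants: 22 silyl ether
Product: 23 14-hydroxy-8β-methacryloyloxygermacra-1(10),4Z,11(13)-trien-12,6α-olide
Conditions: HF·pyridine, pyridine/THF, 0 → 23 °C
Reagents that add atoms: none
Why: Buffered fluoride cleaves the primary allylic silyl ether without the basicity of Bu4NF, which would attack the two acrylate units.

Step 18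
Reactants: 23 allylic alcohol
Product: 24 1β,10α-epoxy-14-hydroxy-8β-methacryloyloxygermacra-4Z,11(13)-dien-12,6α-olide (1R,10S)
Conditions: VO(acac)2 (5 mol %), t-BuOOH, CH2Cl2, 0 °C
Reagents that add atoms: tert-butyl hydroperoxide, CC(C)(C)OO
Why: Hydroxyl-directed epoxidation: the C14 alkoxide binds vanadium, so only the allylic-alcohol alkene C1=C10 reacts, while the isolated C4=C5 bond and the two electron-poor alkenes do not. Syn addition to the ring-trans alkene gives the trans epoxide, and delivery to the peripheral face of the conformer with C14 on the β side (the side of O8 and C11) gives 1β,10α.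

Step 19
Reactants: 24 epoxy alcohol
Product: 25 14-acetoxy-1β,10α-epoxy-8β-methacryloyloxygermacra-4Z,11(13)-dien-12,6α-olide (1R,6R,7R,8R,10S; target)
Conditions: Ac2O, pyridine, DMAP (cat.), CH2Cl2, 0 °C
Reagents that add atoms: acetic anhydride, CC(=O)OC(C)=O
Why: Acetylation of the primary epoxy alcohol under mild base; no acid is present, so the epoxide and the diene are safe.

## Compound list

1 | (−)-shikimic acid | C1[C@H]([C@@H]([C@@H](C=C1C(=O)O)O)O)O | starting material
2 | methyl shikimate | C1[C@H]([C@@H]([C@@H](C=C1C(=O)OC)O)O)O | intermediate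
3 | methyl 3,4-O-isopropylideneshikimate; methyl (3aR,7R,7aS)-7-hydroxy-2,2-dimethyl-3a,6,7,7a-tetrahydro-1,3-benzodioxole-5-carboxylate | C1[C@H]([C@H]2[C@@H](C=C1C(=O)OC)OC(C)(C)O2)O | intermediate
4 | 3,4-O-isopropylideneshikimyl alcohol; (3aR,7R,7aS)-5-(hydroxymethyl)-2,2-dimethyl-3a,6,7,7a-tetrahydro-1,3-benzodioxol-7-ol | C1[C@H]([C@H]2[C@@H](C=C1CO)OC(C)(C)O2)O | intermediate
5 | 7-O-TBDPS ether of 4 | C1[C@H]([C@H]2[C@@H](C=C1CO[Si](c3ccccc3)(c4ccccc4)C(C)(C)C)OC(C)(C)O2)O | intermediate
6 | 5-O-PMB-7-O-TBDPS-3,4-O-isopropylideneshikimyl alcohol | C1[C@H]([C@H]2[C@@H](C=C1CO[Si](c3ccccc3)(c4ccccc4)C(C)(C)C)OC(C)(C)O2)OCc5ccc(OC)cc5 | intermediate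
7 | 5-O-PMB-7-O-TBDPS-shikimyl alcohol (3,4-diol) | C1[C@H]([C@@H]([C@@H](C=C1CO[Si](c2ccccc2)(c3ccccc3)C(C)(C)C)O)O)OCc2ccc(OC)cc2 | intermediate
8 | (5R,6S)-6-hydroxy-5-[(4-methoxybenzyl)oxy]-3-{[(tert-butyldiphenylsilyl)oxy]methyl}cyclohex-2-en-1-one | C1[C@H]([C@@H](C(=O)C=C1CO[Si](c2ccccc2)(c3ccccc3)C(C)(C)C)O)OCc2ccc(OC)cc2 | intermediate
9 | (1S,6R)-6-[(4-methoxybenzyl)oxy]-2-oxo-4-{[(tert-butyldiphenylsilyl)oxy]methyl}cyclohex-3-en-1-yl acetate | C1[C@H]([C@@H](C(=O)C=C1CO[Si](c2ccccc2)(c3ccccc3)C(C)(C)C)OC(C)=O)OCc2ccc(OC)cc2 | intermediate
10 | (5R)-5-[(4-methoxybenzyl)oxy]-3-{[(tert-butyldiphenylsilyl)oxy]methyl}cyclohex-2-en-1-one | O=C1C=C(CO[Si](c2ccccc2)(c3ccccc3)C(C)(C)C)C[C@@H](OCc2ccc(OC)cc2)C1 | intermediate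
11 | methylenecyclobutane | C=C1CCC1 | starting material
12 | 1-methylcyclobutene | CC1=CCC1 | intermediate
13 | cis,anti,cis-9-[(4-methoxybenzyl)oxy]-5-methyl-1-{[(tert-butyldiphenylsilyl)oxy]methyl}tricyclo[4.4.0.0^2,5]decan-7-one (cyclobutane anti to the C9 ether) | O=C1C[C@H](OCc2ccc(OC)cc2)C[C@@]2(CO[Si](c3ccccc3)(c4ccccc4)C(C)(C)C)[C@@H]3CC[C@]3(C)[C@@H]12 | intermediate
14 | (2Z,6Z,9R)-9-[(4-methoxybenzyl)oxy]-3-methyl-7-{[(tert-butyldiphenylsilyl)oxy]methyl}cyclodeca-2,6-dien-1-one | C1[C@H](OCc2ccc(OC)cc2)C/C(CO[Si](c3ccccc3)(c4ccccc4)C(C)(C)C)=C/CC/C(C)=C\C1=O | intermediate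
15 | methyl 2-[(1R,3Z,7Z,10R)-10-[(4-methoxybenzyl)oxy]-4-methyl-2-oxo-8-{[(tert-butyldiphenylsilyl)oxy]methyl}cyclodeca-3,7-dien-1-yl]acetate | COC(=O)C[C@@H]1[C@H](OCc2ccc(OC)cc2)C/C(CO[Si](c3ccccc3)(c4ccccc4)C(C)(C)C)=C/CC/C(C)=C\C1=O | intermediate
16 | 6α-hydroxy ester (C6 alcohol of 15, OH trans to the C7 side chain) | COC(=O)C[C@@H]1[C@H](OCc2ccc(OC)cc2)C/C(CO[Si](c3ccccc3)(c4ccccc4)C(C)(C)C)=C/CC/C(C)=C\[C@H]1O | intermediate
17 | (3aR,4R,6Z,10Z,11aR)-4-[(4-methoxybenzyl)oxy]-10-methyl-6-{[(tert-butyldiphenylsilyl)oxy]methyl}-3a,4,5,8,9,11a-hexahydrocyclodeca[b]furan-2(3H)-one | COc1ccc(CO[C@@H]2C/C(CO[Si](c3ccccc3)(c4ccccc4)C(C)(C)C)=C/CC/C(C)=C\[C@H]3OC(=O)C[C@@H]32)cc1 | intermediate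
18 | C11 dimethylaminomethyl lactone (Mannich base of 17; C11 epimers) | COc1ccc(CO[C@@H]2C/C(CO[Si](c3ccccc3)(c4ccccc4)C(C)(C)C)=C/CC/C(C)=C\[C@H]3OC(=O)C(CN(C)C)[C@@H]32)cc1 | intermediate
19 | C11 trimethylammoniomethyl lactone iodide (methiodide of 18) | COc1ccc(CO[C@@H]2C/C(CO[Si](c3ccccc3)(c4ccccc4)C(C)(C)C)=C/CC/C(C)=C\[C@H]3OC(=O)C(C[N+](C)(C)C)[C@@H]32)cc1.[I-] | intermediate
20 | 8β-(4-methoxybenzyloxy)-14-(tert-butyldiphenylsilyloxy)germacra-1(10),4Z,11(13)-trien-12,6α-olide | COc1ccc(CO[C@@H]2C/C(CO[Si](c3ccccc3)(c4ccccc4)C(C)(C)C)=C/CC/C(C)=C\[C@H]3OC(=O)C(=C)[C@@H]32)cc1 | intermediate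
21 | 8β-hydroxy-14-(tert-butyldiphenylsilyloxy)germacra-1(10),4Z,11(13)-trien-12,6α-olide | O[C@@H]1C/C(CO[Si](c2ccccc2)(c3ccccc3)C(C)(C)C)=C/CC/C(C)=C\[C@H]2OC(=O)C(=C)[C@@H]21 | intermediate
22 | 8β-methacryloyloxy-14-(tert-butyldiphenylsilyloxy)germacra-1(10),4Z,11(13)-trien-12,6α-olide | C=C(C)C(=O)O[C@@H]1C/C(CO[Si](c2ccccc2)(c3ccccc3)C(C)(C)C)=C/CC/C(C)=C\[C@H]2OC(=O)C(=C)[C@@H]21 | intermediate
23 | 14-hydroxy-8β-methacryloyloxygermacra-1(10),4Z,11(13)-trien-12,6α-olide | C=C(C)C(=O)O[C@@H]1C/C(CO)=C/CC/C(C)=C\[C@H]2OC(=O)C(=C)[C@@H]21 | intermediate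
24 | 1β,10α-epoxy-14-hydroxy-8β-methacryloyloxygermacra-4Z,11(13)-dien-12,6α-olide | C=C(C)C(=O)O[C@@H]1C[C@@]2(CO)O[C@@H]2CC/C(C)=C\[C@H]2OC(=O)C(=C)[C@@H]21 | intermediate
25 | 14-acetoxy-1β,10α-epoxy-8β-methacryloyloxygermacra-4Z,11(13)-dien-12,6α-olide (1R,6R,7R,8R,10S) | C=C(C)C(=O)O[C@@H]1C[C@@]2(COC(C)=O)O[C@@H]2CC/C(C)=C\[C@H]2OC(=O)C(=C)[C@@H]21 | target

## Step count and risks

Total: 19 steps. Longest linear sequence: 18 steps (steps 1–8 and 10–19); step 9 is the one-step side branch.

**Step 10 (key step).** Most likely failure: loss of regiocontrol (head-to-tail closure) or consumption of the enone triplet by hydrogen abstraction from the allylic C–H bonds of the alkene, because the methyl group of 12 biases the addition only sterically.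
Fallback: irradiate 10 with methyl cyclobut-1-ene-1-carboxylate instead. An electron-poor alkene adds with its acceptor-bearing carbon next to the enone α-carbon, so electronic and steric preferences coincide and give the C15-ester photoadduct F1. LiAlH4 reduces ketone and ester to the diol F2; selective sulfonylation of the primary hydroxyl (TsCl, pyridine) gives the tosylate F3; LiBHEt3 displaces the tosylate to leave the C4 methyl in the C6 alcohol F4; Dess–Martin oxidation returns the ketone. The fallback sets out from 10 and rejoins the route at 13.

**Step 11.** Most likely failure: Cope rearrangement of the product to a divinylcyclohexanone, or opening to the 4E enone, which rearranges faster still; both stem from the temperature needed to break an unactivated bicyclohexane.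
Fallback: convert 13 with LiN(i-Pr)2 and Me3SiCl into the C6–C7 trimethylsilyl enol ether F5. The C5 radical of the fragmentation is then allylic, so the ring should open at lower temperature to the silyl dienol ether F6. MeLi regenerates the lithium enolate of step 12 directly, and methyl bromoacetate gives the keto ester. The fallback sets out from 13 and rejoins at 15.

**Step 12.** Most likely failure: poor or reversed facial selectivity at C7, because an ether that prefers to sit out of the enolate plane would send C11 trans to O8; β-elimination of the C8 ether from the enolate on warming is the second risk.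
Fallback: set C7 on the rigid six-membered ring before ring expansion. Aldol condensation of 13 with methyl glyoxylate (LiN(i-Pr)2; then MsCl, Et3N, DBU) gives the (E)-alkylidene keto ester F7. Allylic 1,3-strain with the alkylidene forces the C8 ether axial, so hydrogenation (H2, Pd/C, pyridine to spare the PMB ether) adds from the face opposite O8 and gives the cis keto ester F8. Thermolysis as in step 11 then opens the ring. The fallback sets out from 13 and rejoins at 15.

**Step 13.** Most likely failure: hydride delivery to the other carbonyl face, giving the 6β-alcohol, because medium-ring ketones react through whichever conformer exposes a face and that cannot be fixed in advance.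
Fallback: accept that outcome and close the lactone with inversion. Reduction of 15 then gives the 6β-hydroxy ester F9, which closes to the cis-fused lactone F10; LiOH opens it to the hydroxy acid F11, and Mitsunobu lactonisation (PPh3, DIAD) displaces the activated allylic C6 oxygen intramolecularly with inversion. The fallback sets out from 15 and rejoins at 17.

**Step 18.** Most likely failure: epoxidation from the other ring face, if the conformer with C14 on the α side reacts; the directing hydroxymethyl can reach either face, so only the ring conformation decides.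
Fallback: replace substrate control by reagent control with a Sharpless–Katsuki epoxidation of 23 (Ti(OiPr)4, L-(+)-diethyl tartrate, t-BuOOH, 4 Å sieves, −20 °C). This tartrate antipode gives (2S)-epoxy alcohols from 2-substituted primary allylic alcohols, which corresponds to 10S here. The fallback sets out from 23 and rejoins at 24 and makes no new compound.

## Further compounds

F1 | step 10 | C15-ester photoadduct (13 with CO2Me in place of the C4 methyl) | O=C1C[C@H](OCc2ccc(OC)cc2)C[C@@]2(CO[Si](c3ccccc3)(c4ccccc4)C(C)(C)C)[C@@H]3CC[C@]3(C(=O)OC)[C@@H]12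
F2 | step 10 | C6,C15-diol (C6 epimers) | OC1C[C@H](OCc2ccc(OC)cc2)C[C@@]2(CO[Si](c3ccccc3)(c4ccccc4)C(C)(C)C)[C@@H]3CC[C@]3(CO)[C@@H]12
F3 | step 10 | C15 tosylate of F2 | OC1C[C@H](OCc2ccc(OC)cc2)C[C@@]2(CO[Si](c3ccccc3)(c4ccccc4)C(C)(C)C)[C@@H]3CC[C@]3(COS(=O)(=O)c5ccc(C)cc5)[C@@H]12
F4 | step 10 | C6 alcohol of 13 (C6 epimers) | OC1C[C@H](OCc2ccc(OC)cc2)C[C@@]2(CO[Si](c3ccccc3)(c4ccccc4)C(C)(C)C)[C@@H]3CC[C@]3(C)[C@@H]12
F5 | step 11 | C6–C7 trimethylsilyl enol ether of 13 | C[Si](C)(C)OC1=C[C@H](OCc2ccc(OC)cc2)C[C@@]2(CO[Si](c3ccccc3)(c4ccccc4)C(C)(C)C)[C@@H]3CC[C@]3(C)[C@@H]12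
F6 | step 11 | C6–C7 trimethylsilyl dienol ether of 14 | [C@@H]1(OCc2ccc(OC)cc2)C/C(CO[Si](c3ccccc3)(c4ccccc4)C(C)(C)C)=C/CC/C(C)=C\C(O[Si](C)(C)C)=C1
F7 | step 12 | (E)-C7 methoxycarbonylmethylidene derivative of 13 | O=C1/C(=C/C(=O)OC)[C@H](OCc2ccc(OC)cc2)C[C@@]2(CO[Si](c3ccccc3)(c4ccccc4)C(C)(C)C)[C@@H]3CC[C@]3(C)[C@@H]12
F8 | step 12 | C7 methoxycarbonylmethyl derivative of 13 (side chain cis to the C8 ether) | O=C1[C@H](CC(=O)OC)[C@H](OCc2ccc(OC)cc2)C[C@@]2(CO[Si](c3ccccc3)(c4ccccc4)C(C)(C)C)[C@@H]3CC[C@]3(C)[C@@H]12
F9 | step 13 | 6β-hydroxy ester (C6 epimer of 16) | COC(=O)C[C@@H]1[C@H](OCc2ccc(OC)cc2)C/C(CO[Si](c3ccccc3)(c4ccccc4)C(C)(C)C)=C/CC/C(C)=C\[C@@H]1O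
F10 | step 13 | cis-fused lactone (C6 epimer of 17) | COc1ccc(CO[C@@H]2C/C(CO[Si](c3ccccc3)(c4ccccc4)C(C)(C)C)=C/CC/C(C)=C\[C@@H]3OC(=O)C[C@@H]32)cc1
F11 | step 13 | 6β-hydroxy acid | OC(=O)C[C@@H]1[C@H](OCc2ccc(OC)cc2)C/C(CO[Si](c3ccccc3)(c4ccccc4)C(C)(C)C)=C/CC/C(C)=C\[C@@H]1O
F0 | step 18 | none | none
A1 | alternative 1 | 8-O-tert-butyldimethylsilyl ether of the 8-desacyl target | CC(C)(C)[Si](C)(C)O[C@@H]1C[C@@]2(COC(C)=O)O[C@@H]2CC/C(C)=C\[C@H]2OC(=O)C(=C)[C@@H]21
A2 | alternative 2 | trans-fused lactone with C11 tert-butoxycarbonyl group (one C11 epimer) | C=C(C)C(=O)O[C@@H]1C/C(CO[Si](C)(C)C(C)(C)C)=C/CC/C(C)=C\[C@H]2OC(=O)[C@@H](C(=O)OC(C)(C)C)[C@@H]21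
A3 | alternative 3 | ten-membered C6 alcohol with C7 2-propenyl unit bearing the C12 PMB ether | COCO[C@@H]1C/C(CO[Si](C(C)C)(C(C)C)C(C)C)=C/CC/C(C)=C\[C@@H](O)[C@@H]1C(=C)COCc1ccc(OC)cc1
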